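**Retrosynthetic overview**

1. Rhodisin ⇒ its hexadeca-O-benzyl ether (hydrogenolysis last). All aromatic rings are bought; only the two pyran rings are built.
2. Both pyran rings and the interflavan bond are disconnected together: C4–C4a in each half (Friedel–Crafts closure onto a C4 acetal carbon) and C4–C8′ (capture of the flavan-4-yl cation). This leads to one acyclic monomer, an aryl ether–acetal–gallate, used for both halves.
3. Monomer ⇒ tri-O-benzylgallic acid + β-aryloxy alcohol ⇒ cis-epoxy acetal + 3,5-bis(benzyloxy)phenol (SN2 at the benzylic carbon makes O1–C2) ⇒ Z-alkenyl dioxolane (Jacobsen epoxidation) ⇒ tri-O-benzylated gallaldehyde + a C2 Wittig salt.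
4. Ring order: the lower pyran ring (F) closes first and is reduced at C4 in the flask; the upper pyran ring (C) closes next in the same flask and its C4 cation is trapped at C8 of the lower unit (4β).

Assumption: the benzyl-protected building blocks (3,4,5-tris(benzyloxy)benzaldehyde, 3,5-bis(benzyloxy)phenol, 3,4,5-tris(benzyloxy)benzoic acid) and the Wittig salt are bought as catalogue compounds.

**Route**

Step 1
Reactants: 1 3,4,5-tris(benzyloxy)benzaldehyde; 2 (1,3-dioxolan-2-ylmethyl)triphenylphosphonium bromide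
Product: 3 2-{(Z)-2-[3,4,5-tris(benzyloxy)phenyl]ethenyl}-1,3-dioxolane
Conditions: 2, KHMDS, THF, −78 → 0 °C; then 1, −78 °C → rt
Reagents that add atoms: none
Why: Salt-free Wittig olefination of a non-stabilised (alkyl-type) ylide with an aromatic aldehyde is kinetically Z-selective, so the cis-alkene needed for the cis-epoxide is the major isomer and the minor E isomer is removed on silica.

Step 2
Reactants: 3 2-{(Z)-2-[3,4,5-tris(benzyloxy)phenyl]ethenyl}-1,3-dioxolane
Product: 4 (2S,3S)-2-(1,3-dioxolan-2-yl)-3-[3,4,5-tris(benzyloxy)phenyl]oxirane (cis-epoxide)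
Conditions: (S,S)-Jacobsen Mn(salen)Cl (5 mol%), 4-phenylpyridine N-oxide (20 mol%), aq NaOCl (pH 11.3), CH2Cl2, 0 °C
Reagents that add atoms: sodium hypochlorite, [Na+].[O-]Cl
Why: Jacobsen–Katsuki epoxidation works best on cis-β-substituted styrenes, and the (S,S) catalyst gives the benzylic (S) centre (the same sense in which the (R,R) catalyst gives (2R,3R)-cis-glycidates), so both epoxide stereocentres are set under basic conditions that spare the acetal and the acid-sensitive epoxide.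

Step 3
Reactants: 4 (2S,3S)-2-(1,3-dioxolan-2-yl)-3-[3,4,5-tris(benzyloxy)phenyl]oxirane; 5 3,5-bis(benzyloxy)phenol
Product: 6 (1S,2R)-2-[3,5-bis(benzyloxy)phenoxy]-1-(1,3-dioxolan-2-yl)-2-[3,4,5-tris(benzyloxy)phenyl]ethan-1-ol
Conditions: Cs2CO3 (0.3 equiv), DMF, 90 °C
Reagents that add atoms: none
Why: Base-mediated SN2 epoxide opening by the phenoxide occurs at the benzylic carbon because the other epoxide carbon is deactivated and shielded by the adjacent acetal; backside attack inverts the benzylic centre to (R) while the carbinol centre stays (S), which is the O,O relationship of a 2,3-cis flavan.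

Step 4
Reactants: 6 (1S,2R)-2-[3,5-bis(benzyloxy)phenoxy]-1-(1,3-dioxolan-2-yl)-2-[3,4,5-tris(benzyloxy)phenyl]ethan-1-ol; 7 3,4,5-tris(benzyloxy)benzoic acid
Product: 8 (1S,2R)-2-[3,5-bis(benzyloxy)phenoxy]-1-(1,3-dioxolan-2-yl)-2-[3,4,5-tris(benzyloxy)phenyl]ethyl 3,4,5-tris(benzyloxy)benzoate
Conditions: DCC, DMAP (cat.), CH2Cl2, 0 °C → rt
Reagents that add atoms: none
Why: Steglich esterification acylates the hindered secondary alcohol without touching either stereocentre, as in standard 3-O-galloylations of benzylated flavan-3-ols.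

Step 5
Reactants: 8 (1S,2R)-2-[3,5-bis(benzyloxy)phenoxy]-1-(1,3-dioxolan-2-yl)-2-[3,4,5-tris(benzyloxy)phenyl]ethyl 3,4,5-tris(benzyloxy)benzoate (3 equiv in total: 2 become the nucleophile, 1 the electrophile)
Product: 11 hexadeca-O-benzyl-rhodisin, via 4-(2-hydroxyethoxy)flavan gallate 9 (not isolated), via octa-O-benzyl-EGCG 10 (not isolated)
Conditions: (i) 8 (2 equiv), TMSOTf (0.3 equiv), CH2Cl2, −78 → −30 °C; Et3SiH (2 equiv), −30 °C; (ii) 8 (1 equiv) added over 2 h, −78 → −40 °C; Et3N quench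
Reagents that add atoms: none
Why: Proposed new method: TMSOTf opens the dioxolane of 8 to an oxocarbenium ion that is trapped intramolecularly by the phloroglucinol-type aryl ether ring in a six-membered Friedel–Crafts closure (closest known types: acid-mediated cyclisation of 3-aryloxypropanal acetals to 4-alkoxychromans and Friedel–Crafts C-glycosylation with 2-O-acyl donors) to give 9, whose 4-alkoxy group ionises to the flavan-4-yl cation as in the known TMSOTf couplings of 4-(2-hydroxyethoxy)flavans; in stage (i) this cation is reduced by Et3SiH (ionic hydrogenation) to 10, and in stage (ii) it is captured by C8 of 10 from the face anti to the participating 3-O-galloyl group, which sets C4 as 4β (3,4-trans) while C2 and C3 of both halves are carried over unchanged from 8.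

Step 6
Reactants: 11 hexadeca-O-benzyl-rhodisin
Product: 12 rhodisin
Conditions: H2 (1 atm), 20% Pd(OH)2/C, THF/MeOH/H2O, rt
Reagents that add atoms: none
Why: Global hydrogenolysis of the sixteen benzyl ethers over Pearlman's catalyst is the standard last step for prodelphinidin gallates and leaves the esters, the interflavan bond and all five stereocentres untouched.

**Compound list**

1 | 3,4,5-tris(benzyloxy)benzaldehyde | O=Cc1cc(OCc2ccccc2)c(OCc2ccccc2)c(OCc2ccccc2)c1 | starting material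
2 | (1,3-dioxolan-2-ylmethyl)triphenylphosphonium bromide | [Br-].C1COC(O1)C[P+](c1ccccc1)(c1ccccc1)c1ccccc1 | starting material
3 | 2-{(Z)-2-[3,4,5-tris(benzyloxy)phenyl]ethenyl}-1,3-dioxolane | C1COC(O1)/C=C\c1cc(OCc2ccccc2)c(OCc2ccccc2)c(OCc2ccccc2)c1 | intermediate
4 | (2S,3S)-2-(1,3-dioxolan-2-yl)-3-[3,4,5-tris(benzyloxy)phenyl]oxirane (cis) | O1[C@H](C2OCCO2)[C@@H]1c1cc(OCc3ccccc3)c(OCc3ccccc3)c(OCc3ccccc3)c1 | intermediate
5 | 3,5-bis(benzyloxy)phenol | Oc1cc(OCc2ccccc2)cc(OCc2ccccc2)c1 | starting material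
6 | (1S,2R)-2-[3,5-bis(benzyloxy)phenoxy]-1-(1,3-dioxolan-2-yl)-2-[3,4,5-tris(benzyloxy)phenyl]ethan-1-ol | O[C@H](C1OCCO1)[C@H](Oc1cc(OCc2ccccc2)cc(OCc2ccccc2)c1)c1cc(OCc2ccccc2)c(OCc2ccccc2)c(OCc2ccccc2)c1 | intermediate
7 | 3,4,5-tris(benzyloxy)benzoic acid | OC(=O)c1cc(OCc2ccccc2)c(OCc2ccccc2)c(OCc2ccccc2)c1 | starting material
8 | (1S,2R)-2-[3,5-bis(benzyloxy)phenoxy]-1-(1,3-dioxolan-2-yl)-2-[3,4,5-tris(benzyloxy)phenyl]ethyl 3,4,5-tris(benzyloxy)benzoate | O=C(O[C@H](C1OCCO1)[C@H](Oc1cc(OCc2ccccc2)cc(OCc2ccccc2)c1)c1cc(OCc2ccccc2)c(OCc2ccccc2)c(OCc2ccccc2)c1)c1cc(OCc2ccccc2)c(OCc2ccccc2)c(OCc2ccccc2)c1 | intermediate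
9 | 4-(2-hydroxyethoxy) derivative of octa-O-benzyl-EGCG: 5,7-bis(benzyloxy)-4-(2-hydroxyethoxy)-2-[3,4,5-tris(benzyloxy)phenyl]chroman-3-yl 3,4,5-tris(benzyloxy)benzoate, C2 and C3 as in EGCG, both C4 epimers | O=C(O[C@@H]1C(OCCO)c2c(OCc3ccccc3)cc(OCc3ccccc3)cc2O[C@@H]1c1cc(OCc3ccccc3)c(OCc3ccccc3)c(OCc3ccccc3)c1)c1cc(OCc3ccccc3)c(OCc3ccccc3)c(OCc3ccccc3)c1 | intermediate
10 | octa-O-benzyl-(−)-epigallocatechin 3-O-gallate, (2R,3R) | O=C(O[C@@H]1Cc2c(OCc3ccccc3)cc(OCc3ccccc3)cc2O[C@@H]1c1cc(OCc3ccccc3)c(OCc3ccccc3)c(OCc3ccccc3)c1)c1cc(OCc3ccccc3)c(OCc3ccccc3)c(OCc3ccccc3)c1 | intermediate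
11 | hexadeca-O-benzyl-rhodisin: per-O-benzyl EGCG-(4β→8)-EGCG, all sixteen phenols as benzyl ethers | O=C(O[C@@H]1[C@@H](c2c(OCc4ccccc4)cc(OCc4ccccc4)c3c2O[C@H](c2cc(OCc4ccccc4)c(OCc4ccccc4)c(OCc4ccccc4)c2)[C@H](OC(=O)c2cc(OCc4ccccc4)c(OCc4ccccc4)c(OCc4ccccc4)c2)C3)c2c(OCc4ccccc4)cc(OCc4ccccc4)cc2O[C@@H]1c1cc(OCc4ccccc4)c(OCc4ccccc4)c(OCc4ccccc4)c1)c1cc(OCc4ccccc4)c(OCc4ccccc4)c(OCc4ccccc4)c1 | intermediate
12 | rhodisin: (−)-epigallocatechin 3-O-gallate-(4β→8)-(−)-epigallocatechin 3-O-gallate | O=C(O[C@@H]1[C@@H](c2c(O)cc(O)c3c2O[C@H](c2cc(O)c(O)c(O)c2)[C@H](OC(=O)c2cc(O)c(O)c(O)c2)C3)c2c(O)cc(O)cc2O[C@@H]1c1cc(O)c(O)c(O)c1)c1cc(O)c(O)c(O)c1 | target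

**Summary**

Total step count: 6. Longest linear sequence: 6 (1 → 3 → 4 → 6 → 8 → 11 → 12).

Three steps most likely to fail:

Step 5. The acetal may cyclise sluggishly next to the acyloxy group, 9 may self-condense to oligomers, some attack may occur at C6, and the benzylic aryl ether may ionise. The fallback sets out from 8 and comes back at 11. Only the reductive half is run on 8 (TMSOTf, then Et3SiH) and octa-O-benzyl-EGCG 10 is isolated. Part of 10 is oxidised at C4 with DDQ in the presence of 2-ethoxyethanol to the 4β-(2-ethoxyethoxy) ether of octa-O-benzyl-EGCG F1. F1 is then condensed with isolated 10 (2–3 equiv, TMSOTf, CH2Cl2, −78 °C, or equimolar with Yb(OTf)3) to give 11. This separates ring formation from interflavan bond formation and makes the C4 electrophile by benzylic C–H oxidation of a preformed flavan instead of by cyclisation.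

Step 3. The electron-rich benzylic carbon may react with SN1 character (loss of stereospecificity), the ambident phenoxide may C-alkylate, or the opening may be slow. The fallback sets out from 1 and comes back at 6. Ando-type Z-selective Horner–Wadsworth–Emmons olefination of 1 with ethyl (diphenoxyphosphoryl)acetate gives ethyl (Z)-3-[3,4,5-tris(benzyloxy)phenyl]acrylate F2. Jacobsen epoxidation with the (S,S) catalyst gives the cis-glycidate F3. The phenoxide of 5 opens F3 at C3 with inversion to the hydroxy ester F4; the ester disfavours a benzylic cation, so the SN2 course typical of 3-arylglycidates is enforced. DIBAL at −78 °C gives the α-hydroxy aldehyde F5, which ethylene glycol/PPTS converts into 6.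

Step 1. The Z/E ratio of this Wittig reaction with an aromatic aldehyde is uncertain. The fallback sets out from 1 and comes back at 3. Ohira–Bestmann homologation of 1 gives the aryl alkyne F6. n-BuLi followed by DMF gives the ynal F7. Ethylene glycol/TsOH gives the alkynyl dioxolane F8. Lindlar semi-hydrogenation (quinoline) then gives 3 as the pure Z isomer.

**Further compounds**

F1 | step 5 | 4β-(2-ethoxyethoxy) ether of octa-O-benzyl-EGCG | O=C(O[C@@H]1[C@@H](OCCOCC)c2c(OCc3ccccc3)cc(OCc3ccccc3)cc2O[C@@H]1c1cc(OCc3ccccc3)c(OCc3ccccc3)c(OCc3ccccc3)c1)c1cc(OCc3ccccc3)c(OCc3ccccc3)c(OCc3ccccc3)c1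
F2 | step 3 | ethyl (Z)-3-[3,4,5-tris(benzyloxy)phenyl]acrylate | CCOC(=O)/C=C\c1cc(OCc2ccccc2)c(OCc2ccccc2)c(OCc2ccccc2)c1
F3 | step 3 | ethyl (2S,3S)-3-[3,4,5-tris(benzyloxy)phenyl]oxirane-2-carboxylate (cis) | O1[C@H](C(=O)OCC)[C@@H]1c1cc(OCc3ccccc3)c(OCc3ccccc3)c(OCc3ccccc3)c1
F4 | step 3 | ethyl (2S,3R)-3-[3,5-bis(benzyloxy)phenoxy]-2-hydroxy-3-[3,4,5-tris(benzyloxy)phenyl]propanoate | O[C@H](C(=O)OCC)[C@H](Oc1cc(OCc2ccccc2)cc(OCc2ccccc2)c1)c1cc(OCc2ccccc2)c(OCc2ccccc2)c(OCc2ccccc2)c1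
F5 | step 3 | (2S,3R)-3-[3,5-bis(benzyloxy)phenoxy]-2-hydroxy-3-[3,4,5-tris(benzyloxy)phenyl]propanal | O[C@H](C=O)[C@H](Oc1cc(OCc2ccccc2)cc(OCc2ccccc2)c1)c1cc(OCc2ccccc2)c(OCc2ccccc2)c(OCc2ccccc2)c1
F6 | step 1 | 1,2,3-tris(benzyloxy)-5-ethynylbenzene | C#Cc1cc(OCc2ccccc2)c(OCc2ccccc2)c(OCc2ccccc2)c1
F7 | step 1 | 3-[3,4,5-tris(benzyloxy)phenyl]prop-2-ynal | O=CC#Cc1cc(OCc2ccccc2)c(OCc2ccccc2)c(OCc2ccccc2)c1
F8 | step 1 | 2-{[3,4,5-tris(benzyloxy)phenyl]ethynyl}-1,3-dioxolane | C1COC(O1)C#Cc1cc(OCc2ccccc2)c(OCc2ccccc2)c(OCc2ccccc2)c1
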